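## Retrosynthetic overview

1. The 1,2-dioxane is the last ring: 6-exo oxa-Michael closure of a tertiary hydroperoxide onto the tiglate-type enoate; the hydroperoxide comes from cobalt-catalysed hydroperoxysilylation of a 1,1-disubstituted alkene.
2. The diene ester is cut at C12–C13 into a C9-vinyl decalinol and a bromodiene ester (B-alkyl Suzuki coupling).
3. The vinyl decalinol comes from a bridged C5–O–C11 γ-lactone (i-Bu2AlH, then Wittig methylenation) that already holds C5, C8, C9 and C10.
4. Key disconnection: the lactone comes from the α-iodo ester of dihydro-β-monocyclofarnesate. C9 reacts as an electrophilic α-acyl radical (an enolonium-type carbon) with nucleophilic C10 of the ring A alkene, and the ester then captures C5. This is the polarity-inverted counterpart of the classical cationic drimane closure.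
5. Ring order: ring A is bought (dihydro-β-ionone), then ring B and the lactone bridge form together, the lactone is opened, and the 1,2-dioxane closes last.

Assumption: the facial sense of the (S)-ligand in step 2 is taken by analogy with (E)-β,β-dialkyl enoates; if the first run gives the 3S ester, the (R)-ligand is used with no other change.

Locants in the explanations: labdane-type numbering for the decalin and linker (C1–C12); the heterocycle is described as dioxane C3/C6 and propanoate C2.

## Route

Step 1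
Reactants: 1 4-(2,6,6-trimethylcyclohex-1-en-1-yl)butan-2-one (dihydro-β-ionone); 2 trimethyl phosphonoacetate
Product: 3 methyl (2E)-3-methyl-5-(2,6,6-trimethylcyclohex-1-en-1-yl)pent-2-enoate
Conditions: NaH, THF, 0 °C to 65 °C; chromatography (AgNO3–silica if needed) to remove the Z isomer
Reagents that add atoms: none
Why: Horner–Wadsworth–Emmons olefination of the methyl ketone gives the trisubstituted enoate with the usual E preference (about 4:1), and the E isomer is isolated because the next step is geometry-specific; no stereocentre is formed.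

Step 2
Reactants: 3 methyl (2E)-3-methyl-5-(2,6,6-trimethylcyclohex-1-en-1-yl)pent-2-enoate
Product: 4 methyl (3R)-3-methyl-5-(2,6,6-trimethylcyclohex-1-en-1-yl)pentanoate
Conditions: Cu(OAc)2·H2O (3 mol%), (S)-DTBM-SEGPHOS (3 mol%), (EtO)2MeSiH (3 equiv), t-BuOH (1.1 equiv), PhMe, 0 °C to rt
Reagents that add atoms: none
Why: Ligand-controlled asymmetric conjugate reduction by copper hydride generated in situ (Buchwald–Lipshutz type) delivers hydride to the Si face of C3 of the E-enoate and sets the 3R methyl centre (future C8), while the unactivated tetrasubstituted ring alkene is inert.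

Step 3
Reactants: 4 methyl (3R)-3-methyl-5-(2,6,6-trimethylcyclohex-1-en-1-yl)pentanoate
Product: 6 methyl (2RS,3R)-2-iodo-3-methyl-5-(2,6,6-trimethylcyclohex-1-en-1-yl)pentanoate, via lithium ester enolate 5 (not isolated)
Conditions: LiN(i-Pr)2 (1.1 equiv), THF, −78 °C; then cannulated into iodine (1.2 equiv), THF, −78 °C
Reagents that add atoms: iodine, [I][I]
Why: Kinetic enolate formation and iodination (Rathke-type α-halogenation) turn the normally nucleophilic α-carbon into a latent electrophilic α-acyl radical; the new C2 centre is an irrelevant mixture because it becomes planar in step 4, and the β-stereocentre is not enolisable.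

Step 4
Reactants: 6 methyl (2RS,3R)-2-iodo-3-methyl-5-(2,6,6-trimethylcyclohex-1-en-1-yl)pentanoate
Product: 8 (1S,2R,4aS,8aR)-4a-hydroxy-2,5,5,8a-tetramethyldecahydronaphthalene-1-carboxylic acid 1,4a-lactone, via tertiary C5 iodide 7 (not isolated)
Conditions: (Bu3Sn)2 (10 mol%), PhH (0.1 M), sunlamp hν, 80 °C; then 80 °C in the dark until 7 is consumed
Reagents that add atoms: none
Why: Curran-type iodine-atom-transfer radical cyclization followed by SN1 lactonization: the electrophilic α-ester radical adds 6-endo to the less hindered C10 of the electron-rich tetrasubstituted alkene through a chair transition state with the C8 methyl and the ester equatorial (the ester is also placed there by allylic strain), which sets C9 (S) and C10 (R) from C8; the tertiary C5 radical takes iodine from 6, and ionization of that iodide is captured by the cis ester carbonyl with loss of iodomethane, so the new C5–O bond (S) is necessarily cis to C9 and hence to the angular methyl.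

Step 5
Reactants: 8 (1S,2R,4aS,8aR)-4a-hydroxy-2,5,5,8a-tetramethyldecahydronaphthalene-1-carboxylic acid 1,4a-lactone
Product: 9 (1S,2R,4aS,8aR)-4a-hydroxy-2,5,5,8a-tetramethyldecahydronaphthalene-1-carbaldehyde 1,4a-hemiacetal (bridged lactol; anomers)
Conditions: i-Bu2AlH (1.1 equiv), CH2Cl2, −78 °C; aq. KNaC4H4O6 work-up
Reagents that add atoms: none
Why: Low-temperature i-Bu2AlH reduction of a lactone stops at the aluminium hemiacetal and gives the lactol without touching any stereocentre (the anomeric centre is inconsequential).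

Step 6
Reactants: 9 (1S,2R,4aS,8aR)-4a-hydroxy-2,5,5,8a-tetramethyldecahydronaphthalene-1-carbaldehyde 1,4a-hemiacetal
Product: 11 (1S,2R,4aS,8aR)-1-ethenyl-2,5,5,8a-tetramethyloctahydronaphthalen-4a(2H)-ol, via ring-opened hydroxy aldehyde 10 (not isolated)
Conditions: Ph3PCH3Br (3.5 equiv), KOt-Bu (3.3 equiv), THF, 0 °C to 50 °C
Reagents that add atoms: methyltriphenylphosphonium bromide, C[P+](c1ccccc1)(c1ccccc1)c1ccccc1.[Br-]
Why: Wittig methylenation of the lactol through its ring-opened hydroxy aldehyde tautomer turns C11 into the vinyl group and frees the tertiary C5 alcohol; C9 is α to the aldehyde but already has the more stable equatorial configuration, so it is not eroded.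

Step 7
Reactants: 12 2,3-dibromoprop-1-ene; 13 allylmagnesium bromide
Product: 14 2-bromohexa-1,5-diene
Conditions: Et2O, 0 °C to rt
Reagents that add atoms: none
Why: SN2-type coupling of the allylic bromide with the allyl Grignard reagent leaves the vinylic bromide untouched; no stereocentre.

Step 8
Reactants: 14 2-bromohexa-1,5-diene; 15 methyl methacrylate (10 equiv)
Product: 16 methyl (2E)-6-bromo-2-methylhepta-2,6-dienoate
Conditions: second-generation Grubbs catalyst RuCl2(=CHPh)(PCy3)(H2IMes) (5 mol%), CH2Cl2, 40 °C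
Reagents that add atoms: none
Why: Olefin cross-metathesis of the monosubstituted alkene with excess methacrylate gives the trisubstituted enoate with high E selectivity, the 2-bromoalkene being a spectator olefin.

Step 9
Reactants: 11 (1S,2R,4aS,8aR)-1-ethenyl-2,5,5,8a-tetramethyloctahydronaphthalen-4a(2H)-ol; 16 methyl (2E)-6-bromo-2-methylhepta-2,6-dienoate
Product: 18 methyl (2E)-8-[(1S,2R,4aS,8aR)-4a-hydroxy-2,5,5,8a-tetramethyldecahydronaphthalen-1-yl]-2-methyl-6-methylideneoct-2-enoate, via B-alkyl-9-BBN borane 17 (not isolated)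
Conditions: 9-BBN (2.5 equiv), THF, 0 °C to rt; then 16 (1.3 equiv), PdCl2(dppf) (5 mol%), AsPh3 (10 mol%), Cs2CO3 (3 equiv), DMF–H2O, rt
Reagents that add atoms: 9-borabicyclo[3.3.1]nonane (9-BBN), C1CCC2CCCC1B2 (its boron is kept in 17 only)
Why: Anti-Markovnikov hydroboration of the only alkene of 11 and B-alkyl Suzuki–Miyaura coupling of the primary alkylborane with the 2-bromoalkene form C12–C13 and the 1,1-disubstituted alkene directly at the right oxidation level without touching a stereocentre.

Step 10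
Reactants: 18 methyl (2E)-8-[(1S,2R,4aS,8aR)-4a-hydroxy-2,5,5,8a-tetramethyldecahydronaphthalen-1-yl]-2-methyl-6-methylideneoct-2-enoate
Product: 19 methyl (2E,6RS)-8-[(1S,2R,4aS,8aR)-4a-hydroxy-2,5,5,8a-tetramethyldecahydronaphthalen-1-yl]-2,6-dimethyl-6-[(triethylsilyl)peroxy]oct-2-enoate
Conditions: Co(thd)2 (10 mol%; thd = 2,2,6,6-tetramethylheptane-3,5-dionate), O2 (1 atm), Et3SiH (2 equiv), ClCH2CH2Cl, rt
Reagents that add atoms: dioxygen, O=O; triethylsilane, CC[SiH](CC)CC
Why: Mukaiyama–Isayama hydroperoxysilylation (hydrogen-atom transfer to the electron-rich 1,1-disubstituted alkene, O2 capture of the tertiary radical, silylation) is Markovnikov and spares the electron-poor trisubstituted enoate; the new peroxy-bearing centre (dioxane C6) has no controlling element and forms about 1:1.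

Step 11
Reactants: 19 methyl (2E,6RS)-8-[(1S,2R,4aS,8aR)-4a-hydroxy-2,5,5,8a-tetramethyldecahydronaphthalen-1-yl]-2,6-dimethyl-6-[(triethylsilyl)peroxy]oct-2-enoate
Product: 21 methyl (2S)-2-[(3S,6R)-6-{2-[(1S,2R,4aS,8aR)-4a-hydroxy-2,5,5,8a-tetramethyldecahydronaphthalen-1-yl]ethyl}-6-methyl-1,2-dioxan-3-yl]propanoate (CNP0274543.2), via free hydroperoxide 20 (not isolated)
Conditions: HCl (cat.), MeOH, 0 °C, 15 min; evaporate; Et2NH (0.5 equiv), CF3CH2OH, rt, 24 h; preparative HPLC
Reagents that add atoms: none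
Why: Acid methanolysis frees the hydroperoxide, which closes by amine-promoted 6-exo intramolecular oxa-Michael addition through a chair transition state (side chain equatorial) followed by protonation at propanoate C2; dioxane C3 and propanoate C2 are set here under weak substrate control only, so the (2S,3S,6R) isomer is separated from its C6 and C2/C3 diastereomers.

## Compound list

1 | 4-(2,6,6-trimethylcyclohex-1-en-1-yl)butan-2-one (dihydro-β-ionone) | CC(=O)CCC1=C(C)CCCC1(C)C | starting material
2 | trimethyl phosphonoacetate | COC(=O)CP(=O)(OC)OC | starting material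
3 | methyl (2E)-3-methyl-5-(2,6,6-trimethylcyclohex-1-en-1-yl)pent-2-enoate | COC(=O)/C=C(\C)CCC1=C(C)CCCC1(C)C | intermediate
4 | methyl (3R)-3-methyl-5-(2,6,6-trimethylcyclohex-1-en-1-yl)pentanoate | COC(=O)C[C@H](C)CCC1=C(C)CCCC1(C)C | intermediate
5 | lithium enolate of 4 | COC([O-])=C[C@H](C)CCC1=C(C)CCCC1(C)C.[Li+] | intermediate (not isolated)
6 | methyl (2RS,3R)-2-iodo-3-methyl-5-(2,6,6-trimethylcyclohex-1-en-1-yl)pentanoate | COC(=O)C(I)[C@H](C)CCC1=C(C)CCCC1(C)C | intermediate
7 | methyl (1S,2R,8aR)-4a-iodo-2,5,5,8a-tetramethyldecahydronaphthalene-1-carboxylate (4a-epimers) | COC(=O)[C@H]1[C@H](C)CCC2(I)C(C)(C)CCC[C@]12C | intermediate (not isolated)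
8 | (1S,2R,4aS,8aR)-4a-hydroxy-2,5,5,8a-tetramethyldecahydronaphthalene-1-carboxylic acid 1,4a-lactone | O=C1[C@H]2[C@H](C)CC[C@]3(O1)C(C)(C)CCC[C@]23C | intermediate
9 | (1S,2R,4aS,8aR)-4a-hydroxy-2,5,5,8a-tetramethyldecahydronaphthalene-1-carbaldehyde 1,4a-hemiacetal (lactol, anomers) | OC1[C@H]2[C@H](C)CC[C@]3(O1)C(C)(C)CCC[C@]23C | intermediate
10 | (1S,2R,4aS,8aR)-4a-hydroxy-2,5,5,8a-tetramethyldecahydronaphthalene-1-carbaldehyde | O=C[C@H]1[C@H](C)CC[C@]2(O)C(C)(C)CCC[C@]12C | intermediate (not isolated)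
11 | (1S,2R,4aS,8aR)-1-ethenyl-2,5,5,8a-tetramethyloctahydronaphthalen-4a(2H)-ol | C=C[C@H]1[C@H](C)CC[C@]2(O)C(C)(C)CCC[C@]12C | intermediate
12 | 2,3-dibromoprop-1-ene | BrCC(Br)=C | starting material
13 | allylmagnesium bromide | C=CC[Mg]Br | starting material
14 | 2-bromohexa-1,5-diene | C=CCCC(Br)=C | intermediate
15 | methyl methacrylate | COC(=O)C(C)=C | starting material
16 | methyl (2E)-6-bromo-2-methylhepta-2,6-dienoate | COC(=O)/C(C)=C/CCC(Br)=C | intermediate
17 | 9-{2-[(1S,2R,4aS,8aR)-4a-hydroxy-2,5,5,8a-tetramethyldecahydronaphthalen-1-yl]ethyl}-9-borabicyclo[3.3.1]nonane | C1CCC2CCCC1B2CC[C@H]3[C@H](C)CC[C@]4(O)C(C)(C)CCC[C@]34C | intermediate (not isolated)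
18 | methyl (2E)-8-[(1S,2R,4aS,8aR)-4a-hydroxy-2,5,5,8a-tetramethyldecahydronaphthalen-1-yl]-2-methyl-6-methylideneoct-2-enoate | COC(=O)/C(C)=C/CCC(=C)CC[C@H]1[C@H](C)CC[C@]2(O)C(C)(C)CCC[C@]12C | intermediate
19 | methyl (2E,6RS)-8-[(1S,2R,4aS,8aR)-4a-hydroxy-2,5,5,8a-tetramethyldecahydronaphthalen-1-yl]-2,6-dimethyl-6-[(triethylsilyl)peroxy]oct-2-enoate | COC(=O)/C(C)=C/CCC(C)(OO[Si](CC)(CC)CC)CC[C@H]1[C@H](C)CC[C@]2(O)C(C)(C)CCC[C@]12C | intermediate
20 | methyl (2E,6RS)-6-hydroperoxy-8-[(1S,2R,4aS,8aR)-4a-hydroxy-2,5,5,8a-tetramethyldecahydronaphthalen-1-yl]-2,6-dimethyloct-2-enoate | COC(=O)/C(C)=C/CCC(C)(OO)CC[C@H]1[C@H](C)CC[C@]2(O)C(C)(C)CCC[C@]12C | intermediate (not isolated)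
21 | methyl (2S)-2-[(3S,6R)-6-{2-[(1S,2R,4aS,8aR)-4a-hydroxy-2,5,5,8a-tetramethyldecahydronaphthalen-1-yl]ethyl}-6-methyl-1,2-dioxan-3-yl]propanoate | COC(=O)[C@@H](C)[C@@H]1CC[C@@](C)(CC[C@H]2[C@H](C)CC[C@]3(O)C(C)(C)CCC[C@]23C)OO1 | target

## Step count and risks

Total step count: 11. Longest linear sequence: 9 (steps 1–6 and 9–11; steps 7–8 make fragment 16). No protecting groups are used.

Stereocentres: C8 is set in step 2; C9, C10 and C5 in step 4; dioxane C6 in step 10 (uncontrolled); dioxane C3 and propanoate C2 in step 11 (weak control).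

Three steps most likely to fail:

**Step 4 (key annulation).** The radical may close 5-exo at C5, or the ester may sit axial in the transition state, which gives the C5/C9-epimeric trans-fused lactone. The hindered tertiary iodide 7 may also eliminate or suffer a 1,2-methyl shift before the strained bridged lactone forms.

Fallback, leaving the route at 4 and returning at 8, a polar epoxide-based closure of ring B. Ester 4 is epoxidised at the ring double bond (mCPBA, NaHCO3, CH2Cl2, 0 °C) to methyl (3R)-3-methyl-5-[(1S,6R)-2,2,6-trimethyl-7-oxabicyclo[4.1.0]heptan-1-yl]pentanoate F1, formed together with its epoxide epimer. LiN(i-Pr)2/Me3SiCl converts it into the trimethylsilyl ketene acetal F2. BF3·OEt2 (CH2Cl2, −78 °C) then opens the epoxide at C10 with anti attack of the ketene acetal carbon (6-endo, chair), and the resulting cis-fused C5 alkoxide closes onto the ester to give lactone 8. The ceiling is about 50 % because the epoxidation is not controlled by C8.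

**Step 10 (hydroperoxysilylation next to the enoate).** The enoate can compete for hydrogen-atom transfer (α-silylperoxy ester), and the product is sensitive.

Fallback, leaving at 11 and 14 and returning at 19, with the enoate installed after the peroxide. Borane 17 is coupled as in step 9 with 2-bromohexa-1,5-diene 14 to give (1S,2R,4aS,8aR)-2,5,5,8a-tetramethyl-1-(3-methylidenehept-6-en-1-yl)octahydronaphthalen-4a(2H)-ol F3. The same cobalt conditions peroxidise its 1,1-disubstituted alkene in preference to the monosubstituted one and give the triethylsilyl peroxide F4. Cross-metathesis of the remaining terminal alkene of F4 with methyl methacrylate 15 (second-generation Grubbs catalyst, CH2Cl2, 40 °C; dialkyl and silyl peroxides tolerate the ruthenium carbene) then gives 19.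

**Step 11 (dioxane closure).** The ring forms, but four diastereomers are expected (about 1:1 at dioxane C6, modest preference at C3/C2), so the yield of 21 after HPLC is low. Base-induced peroxide fragmentation is a further loss.

Fallback, leaving at 16 and 11 and returning at 21, an auxiliary-controlled closure. Fragment 16 is saponified (LiOH, THF–H2O) to (2E)-6-bromo-2-methylhepta-2,6-dienoic acid F5 and activated as its pivalic mixed anhydride F6 (t-BuCOCl, Et3N). This is joined to lithiated 4-benzyl-1,3-oxazolidin-2-one (enantiomer chosen to give the configuration of 21) to give the N-enoyl imide F7. Coupling with borane 17 as in step 9 gives the imide diene F8, and hydroperoxysilylation as in step 10 gives the silyl peroxide F9. Desilylation gives the hydroperoxide F10, which closes with Et2NH/CF3CH2OH onto the more electrophilic imide. The benzyl group is intended to shield one face of the acceptor and of the derived enolate, giving the dioxane imide F11 and leaving only the two C6 epimers to separate. MeOMgBr/MeOH at 0 °C then gives 21 and returns the auxiliary.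

## Further compounds

F1 | step 4 | methyl (3R)-3-methyl-5-[(1S,6R)-2,2,6-trimethyl-7-oxabicyclo[4.1.0]heptan-1-yl]pentanoate | COC(=O)C[C@H](C)CC[C@@]12O[C@]1(C)CCCC2(C)C
F2 | step 4 | ({(3R)-1-methoxy-3-methyl-5-[(1S,6R)-2,2,6-trimethyl-7-oxabicyclo[4.1.0]heptan-1-yl]pent-1-en-1-yl}oxy)trimethylsilane | COC(O[Si](C)(C)C)=C[C@H](C)CC[C@@]12O[C@]1(C)CCCC2(C)C
F3 | step 10 | (1S,2R,4aS,8aR)-2,5,5,8a-tetramethyl-1-(3-methylidenehept-6-en-1-yl)octahydronaphthalen-4a(2H)-ol | C=CCCC(=C)CC[C@H]1[C@H](C)CC[C@]2(O)C(C)(C)CCC[C@]12C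
F4 | step 10 | (1S,2R,4aS,8aR)-2,5,5,8a-tetramethyl-1-{3-methyl-3-[(triethylsilyl)peroxy]hept-6-en-1-yl}octahydronaphthalen-4a(2H)-ol (epimers at the peroxy carbon) | C=CCCC(C)(OO[Si](CC)(CC)CC)CC[C@H]1[C@H](C)CC[C@]2(O)C(C)(C)CCC[C@]12C
F5 | step 11 | (2E)-6-bromo-2-methylhepta-2,6-dienoic acid | OC(=O)/C(C)=C/CCC(Br)=C
F6 | step 11 | (2E)-6-bromo-2-methylhepta-2,6-dienoic 2,2-dimethylpropanoic anhydride | CC(C)(C)C(=O)OC(=O)/C(C)=C/CCC(Br)=C
F7 | step 11 | 4-benzyl-3-[(2E)-6-bromo-2-methylhepta-2,6-dienoyl]-1,3-oxazolidin-2-one (one enantiomer; auxiliary stereocentre left unspecified in the SMILES of F7–F11) | O=C1OCC(Cc2ccccc2)N1C(=O)/C(C)=C/CCC(Br)=C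
F8 | step 11 | 4-benzyl-3-{(2E)-8-[(1S,2R,4aS,8aR)-4a-hydroxy-2,5,5,8a-tetramethyldecahydronaphthalen-1-yl]-2-methyl-6-methylideneoct-2-enoyl}-1,3-oxazolidin-2-one | O=C1OCC(Cc2ccccc2)N1C(=O)/C(C)=C/CCC(=C)CC[C@H]3[C@H](C)CC[C@]4(O)C(C)(C)CCC[C@]34C
F9 | step 11 | 4-benzyl-3-{(2E,6RS)-8-[(1S,2R,4aS,8aR)-4a-hydroxy-2,5,5,8a-tetramethyldecahydronaphthalen-1-yl]-2,6-dimethyl-6-[(triethylsilyl)peroxy]oct-2-enoyl}-1,3-oxazolidin-2-one | O=C1OCC(Cc2ccccc2)N1C(=O)/C(C)=C/CCC(C)(OO[Si](CC)(CC)CC)CC[C@H]3[C@H](C)CC[C@]4(O)C(C)(C)CCC[C@]34C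
F10 | step 11 | 4-benzyl-3-{(2E,6RS)-6-hydroperoxy-8-[(1S,2R,4aS,8aR)-4a-hydroxy-2,5,5,8a-tetramethyldecahydronaphthalen-1-yl]-2,6-dimethyloct-2-enoyl}-1,3-oxazolidin-2-one | O=C1OCC(Cc2ccccc2)N1C(=O)/C(C)=C/CCC(C)(OO)CC[C@H]3[C@H](C)CC[C@]4(O)C(C)(C)CCC[C@]34C
F11 | step 11 | 4-benzyl-3-{(2S)-2-[(3S,6R)-6-{2-[(1S,2R,4aS,8aR)-4a-hydroxy-2,5,5,8a-tetramethyldecahydronaphthalen-1-yl]ethyl}-6-methyl-1,2-dioxan-3-yl]propanoyl}-1,3-oxazolidin-2-one | O=C1OCC(Cc2ccccc2)N1C(=O)[C@@H](C)[C@@H]5CC[C@@](C)(CC[C@H]3[C@H](C)CC[C@]4(O)C(C)(C)CCC[C@]34C)OO5
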